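**Plan**
1. Cuts (side chain numbered from benzylic C1′): aryl C3–C1′ (B-alkyl Suzuki–Miyaura), C1′=C2′ (methylenation), C3′–C4′ (enolate alkylation), aryl C1–acyl (Friedel–Crafts).
2. Enabling feature: the only stereocentre is the acyclic tertiary carbinol C3′. It holds O, CH3 and C2′, the same set (O, CH3, carboxyl C) that surrounds C2 of lactic acid, so only H has to give way to the homoprenyl arm C4′–C8′.
3. Chain: (R)-lactic acid is tied into a five-membered pivalaldehyde acetal and its enolate is homoprenylated. The temporary ring is then reduced away and the old carboxyl carbon ends as C2′ of a vinyl group.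
4. Union: the benzene ring, the only ring of the target, is bought as phloroglucinol, so no ring of the target is built. It is acylated, MOM-protected and iodinated; hydroboration of the vinyl group at C1′ and cross-coupling join the halves, and acid frees the four hydroxyls.
5. Stereochemistry: the lactate centre sets the acetal centre, vanishes on enolisation and is rebuilt by attack anti to tert-butyl, so homoprenyl replaces H with net retention. No later step breaks a bond at C3′.

Key step: step 3

Remark on the chemistry: C3′ of the target is read as (S). The vinyl intermediate of the route is the silyl ether of (S)-linalool; it is built de novo so that its enantiopurity rests on a crystalline acetal and not on the variable optical purity of the natural oil.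

**Step 1**
Reactants: 1 (R)-lactic acid; 2 pivalaldehyde
Product: 3 (2R,5R)-2-tert-butyl-5-methyl-1,3-dioxolan-4-one (cis isomer)
Conditions: p-TsOH·H2O (cat.), H2SO4 (cat.), pentane, reflux, Dean–Stark trap; crystallisation from pentane/Et2O, −78 °C
Reagents that add atoms: none
Why: Acid-catalysed acetalisation with azeotropic removal of water is reversible, so the lactate centre sets the new acetal centre C2 under thermodynamic control in favour of the cis isomer, and low-temperature crystallisation should remove the trans isomer.

**Step 2**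
Reactants: 4 5-bromo-2-methylpent-2-ene
Product: 5 5-iodo-2-methylpent-2-ene
Conditions: NaI, acetone, reflux, dark
Reagents that add atoms: sodium iodide, [Na+].[I-]
Why: Finkelstein halide exchange (SN2) is driven by precipitation of sodium bromide and gives the faster electrophile that a thermally fragile enolate needs.

**Step 3**
Reactants: 3 (2R,5R)-2-tert-butyl-5-methyl-1,3-dioxolan-4-one; 5 5-iodo-2-methylpent-2-ene
Product: 7 (2R,5S)-2-tert-butyl-5-methyl-5-(4-methylpent-3-en-1-yl)-1,3-dioxolan-4-one, via lithium enolate 6 (not isolated)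
Conditions: LDA, THF, −78 °C; then 5 (excess), THF/DMPU, −78 → −30 °C; aq NH4Cl
Reagents that add atoms: none
Why: LDA removes the C5 proton to give the planar lithium enolate 6, in which the lactate centre is erased and only the acetal centre C2 survives, and SN2 attack of C5 on the primary iodide then forms C3′–C4′. The closest known reaction type is the alkylation of 2-tert-butyl-1,3-dioxolan-4-one enolates with self-regeneration of the stereocentre, which is established for unactivated primary iodides as well as for allylic and benzylic halides. No ring is closed; the five-membered acetal ring is only carried through. The new quaternary centre is controlled by the tert-butyl group, which blocks its own face of the nearly flat ring, so the electrophile enters trans to it, methyl stays cis to tert-butyl and homoprenyl takes the place of H with net retention (5R becomes 5S only through the change of priorities). The step needs diastereofacial selectivity, which that group secures, and it needs substitution to outrun E2 elimination of the homoallylic iodide and self-condensation of the enolate, for which low temperature, the dipolar cosolvent and an excess of iodide are chosen.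

**Step 4**
Reactants: 7 (2R,5S)-2-tert-butyl-5-methyl-5-(4-methylpent-3-en-1-yl)-1,3-dioxolan-4-one
Product: 8 (2S)-2,6-dimethylhept-5-ene-1,2-diol
Conditions: LiAlH4, Et2O, 0 °C → rt; aq NaOH work-up
Reagents that add atoms: none
Why: Hydride reduction of the lactone-type carbonyl (LiAlH4 ester reduction) opens the ring and the released hemiacetal collapses, while no bond at the quaternary centre is broken, so its configuration is kept.

**Step 5**
Reactants: 8 (2S)-2,6-dimethylhept-5-ene-1,2-diol
Product: 9 (2S)-2,6-dimethyl-1,2-bis(triethylsilyloxy)hept-5-ene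
Conditions: TESOTf (excess), 2,6-lutidine, CH2Cl2, 0 °C → rt
Reagents that add atoms: triethylsilyl trifluoromethanesulfonate (TESOTf), CC[Si](CC)(CC)OS(=O)(=O)C(F)(F)F
Why: Silylation with a silyl triflate and a hindered pyridine base is reactive enough to cap the tertiary as well as the primary hydroxyl, and it stays buffered so the carbinol cannot ionise.

**Step 6**
Reactants: 9 (2S)-2,6-dimethyl-1,2-bis(triethylsilyloxy)hept-5-ene
Product: 10 (2S)-2,6-dimethyl-2-(triethylsilyloxy)hept-5-enal
Conditions: (COCl)2, DMSO, CH2Cl2, −78 → −40 °C; Et3N, −78 °C → rt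
Reagents that add atoms: none
Why: In the known direct Swern oxidation of primary triethylsilyl ethers the activated DMSO attacks only the unhindered primary O–Si unit, whereas the tertiary silyl ether is shielded and has no carbinol hydrogen, and the aldehyde formed has no α-hydrogen and cannot epimerise.

**Step 7**
Reactants: 10 (2S)-2,6-dimethyl-2-(triethylsilyloxy)hept-5-enal
Product: 11 triethyl{[(3S)-3,7-dimethylocta-1,6-dien-3-yl]oxy}silane (TES ether of (S)-linalool)
Conditions: Ph3PCH3Br, KOt-Bu, THF, 0 °C; then 10, 0 °C → rt
Reagents that add atoms: methyltriphenylphosphonium bromide, C[P+](c1ccccc1)(c1ccccc1)c1ccccc1.[Br-]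
Why: Wittig methylenation with the small non-stabilised ylide is reliable on α-quaternary aldehydes and brings in C1′ without touching C3′.

**Step 8**
Reactants: 12 phloroglucinol
Product: 13 2-methyl-1-(2,4,6-trihydroxyphenyl)propan-1-one (phlorisobutyrophenone)
Conditions: i-PrCOCl, AlCl3, CH2Cl2/PhNO2, 0 → 45 °C; aq HCl
Reagents that add atoms: isobutyryl chloride, CC(C)C(=O)Cl
Why: Friedel–Crafts C-acylation of the strongly activated ring should stop after one acyl group because the aluminium-chelated aryl ketone is deactivated.

**Step 9**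
Reactants: 13 2-methyl-1-(2,4,6-trihydroxyphenyl)propan-1-one
Product: 14 2-methyl-1-[2,4,6-tris(methoxymethoxy)phenyl]propan-1-one
Conditions: NaH (excess), MOMCl (excess), THF/DMF, 0 °C → rt
Reagents that add atoms: chloromethyl methyl ether (MOMCl), COCCl
Why: Williamson-type O-alkylation of the phenoxides with the hard electrophile MOMCl needs the strong base to break the hydrogen bonds of the two ortho hydroxyls to the ketone.

**Step 10**
Reactants: 14 2-methyl-1-[2,4,6-tris(methoxymethoxy)phenyl]propan-1-one
Product: 15 1-[3-iodo-2,4,6-tris(methoxymethoxy)phenyl]-2-methylpropan-1-one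
Conditions: NIS (1 equiv), MeCN, 0 °C → rt, dark
Reagents that add atoms: N-iodosuccinimide (NIS), O=C1CCC(=O)N1I
Why: Electrophilic aromatic iodination takes place at one of the two equivalent free ring positions, each activated by three alkoxy groups, and one equivalent of NIS together with the bulk of the first iodine should hold it at the mono-iodide.

**Step 11**
Reactants: 11 triethyl{[(3S)-3,7-dimethylocta-1,6-dien-3-yl]oxy}silane; 15 1-[3-iodo-2,4,6-tris(methoxymethoxy)phenyl]-2-methylpropan-1-one
Product: 17 1-{3-[(3S)-3,7-dimethyl-3-(triethylsilyloxy)oct-6-en-1-yl]-2,4,6-tris(methoxymethoxy)phenyl}-2-methylpropan-1-one, via B-alkyl-9-BBN borane 16 (not isolated)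
Conditions: 9-BBN, THF, 0 °C → rt; then 3 M aq K3PO4, 15, Pd(OAc)2 (cat.), SPhos (cat.), THF/H2O, 60 °C
Reagents that add atoms: none
Why: Anti-Markovnikov hydroboration with 9-BBN selects the monosubstituted vinyl group over the trisubstituted C6′=C7′ alkene by a wide margin, and B-alkyl Suzuki–Miyaura coupling with a bulky electron-rich biarylphosphine then joins C1′ to the di-ortho-substituted aryl iodide without involving C3′.

**Step 12**
Reactants: 17 1-{3-[(3S)-3,7-dimethyl-3-(triethylsilyloxy)oct-6-en-1-yl]-2,4,6-tris(methoxymethoxy)phenyl}-2-methylpropan-1-one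
Product: 18 1-{2,4,6-trihydroxy-3-[(3S)-3-hydroxy-3,7-dimethyloct-6-en-1-yl]phenyl}-2-methylpropan-1-one (target)
Conditions: 3 M aq HCl, MeOH, rt → 40 °C
Reagents that add atoms: none
Why: Acid-catalysed acetal exchange with methanol removes the three MOM groups and the same medium solvolyses the TES ether, while dilute acid near room temperature should leave the saturated tertiary carbinol and the trisubstituted alkene untouched.

**Compound list**
1 | (R)-lactic acid | C[C@@H](O)C(=O)O | starting material
2 | pivalaldehyde | CC(C)(C)C=O | starting material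
3 | (2R,5R)-2-tert-butyl-5-methyl-1,3-dioxolan-4-one (cis) | C[C@H]1O[C@@H](C(C)(C)C)OC1=O | intermediate
4 | 5-bromo-2-methylpent-2-ene | CC(C)=CCCBr | starting material
5 | 5-iodo-2-methylpent-2-ene | CC(C)=CCCI | intermediate
6 | lithium (2R)-2-tert-butyl-5-methyl-1,3-dioxol-4-olate | CC1=C([O-])O[C@H](C(C)(C)C)O1.[Li+] | intermediate
7 | (2R,5S)-2-tert-butyl-5-methyl-5-(4-methylpent-3-en-1-yl)-1,3-dioxolan-4-one (methyl cis to tert-butyl) | CC(C)=CCC[C@]1(C)O[C@@H](C(C)(C)C)OC1=O | intermediate
8 | (2S)-2,6-dimethylhept-5-ene-1,2-diol | CC(C)=CCC[C@](C)(O)CO | intermediate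
9 | (2S)-2,6-dimethyl-1,2-bis(triethylsilyloxy)hept-5-ene | CC(C)=CCC[C@](C)(O[Si](CC)(CC)CC)CO[Si](CC)(CC)CC | intermediate
10 | (2S)-2,6-dimethyl-2-(triethylsilyloxy)hept-5-enal | CC(C)=CCC[C@](C)(O[Si](CC)(CC)CC)C=O | intermediate
11 | triethyl{[(3S)-3,7-dimethylocta-1,6-dien-3-yl]oxy}silane | CC(C)=CCC[C@](C)(O[Si](CC)(CC)CC)C=C | intermediate
12 | phloroglucinol | Oc1cc(O)cc(O)c1 | starting material
13 | 2-methyl-1-(2,4,6-trihydroxyphenyl)propan-1-one | CC(C)C(=O)c1c(O)cc(O)cc1O | intermediate
14 | 2-methyl-1-[2,4,6-tris(methoxymethoxy)phenyl]propan-1-one | CC(C)C(=O)c1c(OCOC)cc(OCOC)cc1OCOC | intermediate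
15 | 1-[3-iodo-2,4,6-tris(methoxymethoxy)phenyl]-2-methylpropan-1-one | CC(C)C(=O)c1c(OCOC)cc(OCOC)c(I)c1OCOC | intermediate
16 | 9-[(3R)-3,7-dimethyl-3-(triethylsilyloxy)oct-6-en-1-yl]-9-borabicyclo[3.3.1]nonane (geometry unchanged; descriptor R only because B ranks below C) | CC(C)=CCC[C@](C)(O[Si](CC)(CC)CC)CCB1C2CCCC1CCC2 | intermediate
17 | 1-{3-[(3S)-3,7-dimethyl-3-(triethylsilyloxy)oct-6-en-1-yl]-2,4,6-tris(methoxymethoxy)phenyl}-2-methylpropan-1-one | CC(C)=CCC[C@](C)(O[Si](CC)(CC)CC)CCc1c(OCOC)cc(OCOC)c(C(=O)C(C)C)c1OCOC | intermediate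
18 | 1-{2,4,6-trihydroxy-3-[(3S)-3-hydroxy-3,7-dimethyloct-6-en-1-yl]phenyl}-2-methylpropan-1-one | CC(C)=CCC[C@](C)(O)CCc1c(O)cc(O)c(C(=O)C(C)C)c1O | target

**Step count**
Total step count: 12.
Longest linear sequence: 8 steps (1, 3, 4, 5, 6, 7, 11, 12).

**Steps most likely to fail**

**Step 3.**
- Risk: substitution at the unactivated homoallylic iodide may be slower than E2 elimination of the iodide by the enolate. It may also be slower than thermal fragmentation or self-condensation of the enolate, so conversion could stall.
- Fallback (sets out from 3, returns at 7): the same enolate 6 is trapped with allyl bromide, a much faster electrophile that cannot eliminate. Under the same facial control this gives the 5-allyl dioxolanone F1. 9-BBN adds to the terminal alkene to give the B-alkyl borane F2, which is oxidised in the same flask with sodium perborate to the primary alcohol F3. Dess–Martin periodinane gives the aldehyde F4. A Wittig reaction with isopropylidenetriphenylphosphorane at low temperature builds C6′=C7′ and delivers 7.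

**Step 11.**
- Risk: transmetalation and reductive elimination at an aryl-palladium flanked by two OMOM groups may be slow. β-Hydride elimination of the alkyl-palladium and reductive loss of iodine from the arene could then consume both partners.
- Fallback (sets out from 16 and 12, returns at 17): the aryl–C1′ bond is made by SN2 alkylation of an aryllithium and the acyl group is attached last. Oxidation of 16 with NaOH/H2O2 gives the primary alcohol F5, and I2/PPh3/imidazole (Appel-type) gives the primary iodide F6. Phloroglucinol 12 with NaH/MOMCl gives 1,3,5-tris(methoxymethoxy)benzene F7. Directed ortho-lithiation with n-BuLi gives the aryllithium F8, and alkylation with F6 in THF/DMPU gives the alkylated arene F9. A second ortho-lithiation at one of the two equivalent positions gives the aryllithium F10, which is acylated with N-methoxy-N-methylisobutyramide to give 17.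

**Step 12.**
- Risk: before the last MOM group has left, acid may ionise the tertiary carbinol or protonate the alkene. Ring closure onto a neighbouring phenol or onto the carbinol oxygen would follow, with loss of the stereocentre.
- Fallback (sets out from 13, returns at 18): fluoride-labile SEM groups replace MOM, so the endgame never sees acid. NaH/SEMCl converts 13 into the tris-SEM ether F11, and NIS gives the iodide F12. Coupling with borane 16 as in step 11 gives the protected product F13. TBAF in THF/DMPU at 40–60 °C removes the three SEM groups and the TES group in one operation, and a buffered work-up gives 18.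

**Further compounds**
F1 | step 3 | (2R,5S)-5-allyl-2-tert-butyl-5-methyl-1,3-dioxolan-4-one | C=CC[C@]1(C)O[C@@H](C(C)(C)C)OC1=O
F2 | step 3 | (2R,5S)-5-[3-(9-borabicyclo[3.3.1]nonan-9-yl)propyl]-2-tert-butyl-5-methyl-1,3-dioxolan-4-one | C1CC2CCCC(C1)B2CCC[C@]1(C)O[C@@H](C(C)(C)C)OC1=O
F3 | step 3 | (2R,5S)-2-tert-butyl-5-(3-hydroxypropyl)-5-methyl-1,3-dioxolan-4-one | OCCC[C@]1(C)O[C@@H](C(C)(C)C)OC1=O
F4 | step 3 | 3-[(2R,4S)-2-tert-butyl-4-methyl-5-oxo-1,3-dioxolan-4-yl]propanal | O=CCC[C@]1(C)O[C@@H](C(C)(C)C)OC1=O
F5 | step 11 | (3S)-3,7-dimethyl-3-(triethylsilyloxy)oct-6-en-1-ol | CC(C)=CCC[C@](C)(O[Si](CC)(CC)CC)CCO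
F6 | step 11 | triethyl{[(3S)-1-iodo-3,7-dimethyloct-6-en-3-yl]oxy}silane | CC(C)=CCC[C@](C)(O[Si](CC)(CC)CC)CCI
F7 | step 11 | 1,3,5-tris(methoxymethoxy)benzene | COCOc1cc(OCOC)cc(OCOC)c1
F8 | step 11 | 2,4,6-tris(methoxymethoxy)phenyllithium | [Li]c1c(OCOC)cc(OCOC)cc1OCOC
F9 | step 11 | triethyl({(3S)-3,7-dimethyl-1-[2,4,6-tris(methoxymethoxy)phenyl]oct-6-en-3-yl}oxy)silane | CC(C)=CCC[C@](C)(O[Si](CC)(CC)CC)CCc1c(OCOC)cc(OCOC)cc1OCOC
F10 | step 11 | 3-[(3S)-3,7-dimethyl-3-(triethylsilyloxy)oct-6-en-1-yl]-2,4,6-tris(methoxymethoxy)phenyllithium | CC(C)=CCC[C@](C)(O[Si](CC)(CC)CC)CCc1c(OCOC)cc(OCOC)c([Li])c1OCOC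
F11 | step 12 | 2-methyl-1-(2,4,6-tris{[2-(trimethylsilyl)ethoxy]methoxy}phenyl)propan-1-one | CC(C)C(=O)c1c(OCOCC[Si](C)(C)C)cc(OCOCC[Si](C)(C)C)cc1OCOCC[Si](C)(C)C
F12 | step 12 | 1-(3-iodo-2,4,6-tris{[2-(trimethylsilyl)ethoxy]methoxy}phenyl)-2-methylpropan-1-one | CC(C)C(=O)c1c(OCOCC[Si](C)(C)C)cc(OCOCC[Si](C)(C)C)c(I)c1OCOCC[Si](C)(C)C
F13 | step 12 | 1-(3-[(3S)-3,7-dimethyl-3-(triethylsilyloxy)oct-6-en-1-yl]-2,4,6-tris{[2-(trimethylsilyl)ethoxy]methoxy}phenyl)-2-methylpropan-1-one | CC(C)=CCC[C@](C)(O[Si](CC)(CC)CC)CCc1c(OCOCC[Si](C)(C)C)cc(OCOCC[Si](C)(C)C)c(C(=O)C(C)C)c1OCOCC[Si](C)(C)C
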